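The ten-membered carbocycle is opened at C3–C4 (germacrane numbering), the bond joining the ring methylene C3 to the methyl-bearing carbon C4 of the Z-configured C4=C5 olefin. One operation, hydroboration of a terminal C2=C3 vinyl group followed by palladium-catalysed sp3–sp2 coupling with a C4 vinyl iodide, forms this bond and closes the ring, with the Z geometry brought in unchanged from the iodide. The cyclisation substrate is a trans-4,5-disubstituted butyrolactone: C6 carries the (Z)-2-iodoprop-1-enyl group, C7 the C8–C3 chain with the C10=C14 methylene and silyl-protected C8 and C1 carbinols, C1 being epimeric to the target so that the hydroperoxide can enter by inversion.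

Key step: step 13

Remark: positions in the text use germacrane numbering (C1 = CH–OOH, C6 = lactone O–CH, C7 = ring fusion, C8 = CH–O-angelate, C11=C13 = lactone methylene, C12 = lactone C=O, C10=C14 = ring methylene).
Assumption: C1 and C8 are carried as TBS and TES ethers; both go on under neutral conditions, neither puts an acidic benzylic C–H next to the bis-allylic carbinol, and TES comes off first.
Assumption: iodoenal 4 is used freshly prepared and kept from light, because Z-β-iodoenals isomerise on standing.
Assumption: (2-bromoprop-2-en-1-yl)trimethylsilane 16 is taken as a commercial reagent.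

Step 1
Reactants: 1 but-2-yn-1-ol
Product: 3 (2Z)-3-iodobut-2-en-1-ol, via cyclic alkenylalanate 2 (not isolated)
Conditions: NaAlH2(OCH2CH2OMe)2, THF, 0 °C → rt; then I2, THF, −78 → 0 °C
Reagents that add atoms: iodine, II
Why: Hydroxyl-directed trans-hydroalumination of the propargylic alcohol places aluminium on C3 inside a five-membered alkoxyalanate, and iodinolysis of the C–Al bond with retention should give the Z-iodoalkene with iodine cis to CH2OH.

Step 2
Reactants: 3 (2Z)-3-iodobut-2-en-1-ol
Product: 4 (2Z)-3-iodobut-2-enal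
Conditions: MnO2, CH2Cl2, rt, dark
Reagents that add atoms: none
Why: Oxidation of an allylic alcohol with activated manganese dioxide is neutral and heterogeneous, so the Z-β-iodoenal should form without isomerisation.

Step 3
Reactants: 5 (4S)-4-benzyl-1,3-oxazolidin-2-one; 6 methyl 4-chloro-4-oxobutanoate
Product: 8 methyl 4-[(4S)-4-benzyl-2-oxo-1,3-oxazolidin-3-yl]-4-oxobutanoate, via lithium oxazolidinide 7 (not isolated)
Conditions: n-BuLi, THF, −78 °C; then 6, −78 → 0 °C
Reagents that add atoms: none
Why: N-Acylation of the lithiated Evans auxiliary by the acid chloride is much faster than attack on the methyl ester.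

Step 4
Reactants: 8 succinate imide; 4 (2Z)-3-iodobut-2-enal
Product: 11 (4S)-4-benzyl-3-{[(2S,3S)-2-[(1Z)-2-iodoprop-1-en-1-yl]-5-oxooxolan-3-yl]carbonyl}-1,3-oxazolidin-2-one, via boron enolate 9 (not isolated), via syn-aldol hydroxy ester 10 (not isolated)
Conditions: n-Bu2BOTf, i-Pr2NEt, CH2Cl2, −78 → 0 °C; then 4, −78 → 0 °C; pH 7 buffer, MeOH, H2O2, 0 °C; then PPTS (cat.), toluene, 50 °C
Reagents that add atoms: none
Why: In this Evans syn-aldol reaction the Z boron enolate of the imide (the ester is not enolised) adds to the aldehyde through a chair transition state on the face left open by the benzyl group, which sets C6 and C7, and lactonisation of the C6 hydroxyl onto the methyl ester turns the syn aldol into the trans lactone.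

Step 5
Reactants: 11 lactone imide
Product: 13 (2S,3S)-2-[(1Z)-2-iodoprop-1-en-1-yl]-5-oxooxolane-3-carboxylic acid, via lithium peroxycarboxylate 12 (not isolated)
Conditions: LiOH, H2O2, THF/H2O, 0 °C; then Na2SO3; HCl to pH 2
Reagents that add atoms: hydrogen peroxide, OO
Why: Hydroperoxide anion cleaves the exocyclic imide carbonyl selectively (Evans auxiliary removal) without epimerising C7, and any lactone opened by hydroxide should close again on acidification because only the C6 hydroxyl can form a five-membered ring.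

Step 6
Reactants: 13 lactone acid
Product: 14 (4R,5S)-4-(hydroxymethyl)-5-[(1Z)-2-iodoprop-1-en-1-yl]oxolan-2-one
Conditions: BH3·SMe2, THF, 0 °C → rt; MeOH
Reagents that add atoms: none
Why: Borane reduces a free carboxylic acid through its acyloxyborane much faster than it reduces a lactone or hydroborates the iodine-deactivated trisubstituted olefin, and the non-basic medium gives the primary alcohol no chance to migrate onto the lactone carbonyl.

Step 7
Reactants: 14 hydroxymethyl lactone
Product: 15 (2S,3S)-2-[(1Z)-2-iodoprop-1-en-1-yl]-5-oxooxolane-3-carbaldehyde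
Conditions: Dess–Martin periodinane, CH2Cl2, 0 °C → rt
Reagents that add atoms: none
Why: Dess–Martin oxidation is mild and non-basic, so the C7 centre next to the new aldehyde should keep its thermodynamically preferred trans configuration.

Step 8
Reactants: 16 (2-bromoprop-2-en-1-yl)trimethylsilane; 17 acrolein
Product: 19 rac-4-[(trimethylsilyl)methyl]penta-1,4-dien-3-ol, via alkenylmagnesium bromide 18 (not isolated)
Conditions: Mg, THF, rt; then 17, −78 °C; aq. NH4Cl
Reagents that add atoms: none
Why: The alkenyl Grignard reagent adds 1,2 to acrolein at low temperature and gives the racemic bis-allylic alcohol that already carries the allylsilane needed for the later fragment union.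

Step 9
Reactants: 19 racemic dienol
Product: 20 (3S)-4-[(trimethylsilyl)methyl]penta-1,4-dien-3-ol
Conditions: Burkholderia cepacia lipase (Amano PS), vinyl acetate, hexane, rt, stopped just past half conversion; chromatography
Reagents that add atoms: none
Why: In this lipase-catalysed kinetic resolution the enzyme should acetylate the (R)-alcohol according to the Kazlauskas rule (vinyl as the small group), so the unreacted (S)-alcohol that sets C1 should be recovered in high enantiomeric purity.

Step 10
Reactants: 20 (S)-dienol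
Product: 21 tert-butyldimethyl{[(3S)-4-[(trimethylsilyl)methyl]penta-1,4-dien-3-yl]oxy}silane
Conditions: TBSCl, imidazole, DMF, rt
Reagents that add atoms: tert-butyldimethylsilyl chloride, CC(C)(C)[Si](C)(C)Cl
Why: Imidazole-mediated silylation is mild enough to spare both the acid- and base-sensitive bis-allylic carbinol and the allylsilane.

Step 11
Reactants: 15 lactone aldehyde; 21 allylsilane
Product: 22 (4R,5S)-4-[(1S,4S)-4-[(tert-butyldimethylsilyl)oxy]-1-hydroxy-3-methylidenehex-5-en-1-yl]-5-[(1Z)-2-iodoprop-1-en-1-yl]oxolan-2-one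
Conditions: BF3·OEt2, CH2Cl2, −78 °C
Reagents that add atoms: none
Why: In this Hosomi–Sakurai allylation the olefin terminus of the allylsilane attacks the BF3-activated aldehyde through an open transition state anti to the bulkier C6 ring carbon (Felkin–Anh), which should give the (8S) carbinol, and loss of the silyl group creates the C10=C14 methylene.

Step 12
Reactants: 22 C8 alcohol
Product: 23 (4S,5S)-4-[(1S,4S)-4-[(tert-butyldimethylsilyl)oxy]-3-methylidene-1-[(triethylsilyl)oxy]hex-5-en-1-yl]-5-[(1Z)-2-iodoprop-1-en-1-yl]oxolan-2-one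
Conditions: TESOTf, 2,6-lutidine, CH2Cl2, −78 °C
Reagents that add atoms: triethylsilyl trifluoromethanesulfonate, CC[Si](CC)(CC)OS(=O)(=O)C(F)(F)F
Why: Rapid silylation with the silyl triflate and a hindered base caps the C8 hydroxyl before it can migrate onto the lactone carbonyl, and the triethylsilyl ether can later be removed while the C1 TBS ether stays.

Step 13
Reactants: 23 diene vinyl iodide
Product: 25 (3aS,4S,7S,10Z,11aR)-7-[(tert-butyldimethylsilyl)oxy]-10-methyl-6-methylidene-4-[(triethylsilyl)oxy]-3a,4,5,6,7,8,9,11a-octahydrocyclodeca[b]furan-2(3H)-one, via C3 alkylborane 24 (not isolated)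
Conditions: Sia2BH (from BH3·THF and 2-methylbut-2-ene), THF, 0 °C; then added by syringe pump to PdCl2(dppf) (cat.), AsPh3, Cs2CO3, DMF/THF/H2O, 50 °C, high dilution, degassed
Reagents that add atoms: none
Why: Disiamylborane adds across the monosubstituted C2=C3 vinyl group with boron on C3, since this hindered dialkylborane reacts much faster with a monosubstituted terminal olefin than with the doubly flanked 1,1-disubstituted C10=C14 olefin or the iodoalkene, a discrimination that 9-BBN-H would not give reliably. Zerovalent palladium, formed from PdCl2(dppf), inserts into the C4–I bond with retention, carbonate-assisted transfer of the primary C3 alkyl group from boron gives an eleven-membered palladacycle, and reductive elimination forms C3–C4. The closest known reaction type is the intramolecular B-alkyl Suzuki–Miyaura coupling used to close medium and large carbocycles. The ten-membered ring is closed by sp3–sp2 coupling between the ring methylene C3 and the methyl-bearing C4 of the trisubstituted olefin, the feature of the target that makes this bond the natural seam. No stereocentre is created: the Z geometry is fixed in the iodide, survives oxidative addition and is the geometry that brings C3 and C6 to the same side of the olefin. Ring closure has to win over oligomerisation, protodeboronation and β-hydride loss, which is addressed by syringe-pump addition into a dilute catalyst solution, by the chelating dppf ligand that speeds reductive elimination, and by the trans-lactone that already holds the two chains on adjacent carbons.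

Step 14
Reactants: 25 ten-membered lactone
Product: 27 C11 dimethylaminomethyl lactone (3-[(dimethylamino)methyl] derivative of 25; C11 epimers), via lithium enolate 26 (not isolated)
Conditions: LiN(i-Pr)2, THF, −78 °C; then Me2N=CH2+ I−, −78 → 0 °C
Reagents that add atoms: N,N-dimethylmethyleneiminium iodide (Eschenmoser's salt), C=[N+](C)C.[I-]
Why: The lactone enolate (C11 is the only enolisable position) is aminomethylated by Eschenmoser's salt in a Mannich reaction, and the new C11 centre is of no consequence because it is removed in the next step.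

Step 15
Reactants: 27 Mannich base
Product: 29 (3aS,4S,7S,10Z,11aR)-7-[(tert-butyldimethylsilyl)oxy]-10-methyl-3,6-dimethylidene-4-[(triethylsilyl)oxy]-3a,4,5,6,7,8,9,11a-octahydrocyclodeca[b]furan-2(3H)-one, via trimethylammonium iodide 28 (not isolated)
Conditions: MeI, CH2Cl2/MeOH, rt; then aq. NaHCO3, rt
Reagents that add atoms: none
Why: Quaternisation followed by mild-base E1cB elimination of trimethylamine should give the exocyclic C11=C13 methylene without touching the silyl ethers.

Step 16
Reactants: 29 α-methylene lactone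
Product: 30 (3aR,4S,7S,10Z,11aR)-7-[(tert-butyldimethylsilyl)oxy]-4-hydroxy-10-methyl-3,6-dimethylidene-3a,4,5,6,7,8,9,11a-octahydrocyclodeca[b]furan-2(3H)-one
Conditions: HF·pyridine, pyridine, THF, 0 °C
Reagents that add atoms: none
Why: Buffered fluoride desilylation removes the more labile triethylsilyl ether at C8 and leaves the C1 TBS ether, while the weakly acidic medium keeps the freed C8 hydroxyl from translactonising or adding to the methylene lactone.

Step 17
Reactants: 30 C8 alcohol; 31 angelic acid ((2Z)-2-methylbut-2-enoic acid)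
Product: 33 (3aR,4S,7S,10Z,11aR)-7-[(tert-butyldimethylsilyl)oxy]-10-methyl-3,6-dimethylidene-2-oxo-2,3,3a,4,5,6,7,8,9,11a-decahydrocyclodeca[b]furan-4-yl (2Z)-2-methylbut-2-enoate, via mixed anhydride 32 (not isolated)
Conditions: 31, 2,4,6-Cl3C6H2COCl, Et3N, toluene, rt; then 30, toluene, 75 °C
Reagents that add atoms: none
Why: Yamaguchi-type esterification through the angelic 2,4,6-trichlorobenzoic mixed anhydride, run without a nucleophilic catalyst, acylates the hindered C8 alcohol while avoiding the addition–elimination pathway that turns angelates into tiglates.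

Step 18
Reactants: 33 angelate
Product: 34 (3aR,4S,7S,10Z,11aR)-7-hydroxy-10-methyl-3,6-dimethylidene-2-oxo-2,3,3a,4,5,6,7,8,9,11a-decahydrocyclodeca[b]furan-4-yl (2Z)-2-methylbut-2-enoate
Conditions: HF·pyridine, THF, 0 °C → rt
Reagents that add atoms: none
Why: Fluoride cleavage of the remaining silyl ether under mildly acidic conditions frees the C1 allylic alcohol without harming the angelate or the α-methylene lactone.

Step 19
Reactants: 34 C1 alcohol
Product: 36 (3aR,4S,7R,10Z,11aR)-7-hydroperoxy-10-methyl-3,6-dimethylidene-2-oxo-2,3,3a,4,5,6,7,8,9,11a-decahydrocyclodeca[b]furan-4-yl (2Z)-2-methylbut-2-enoate (CNP0105813.1), via C1 mesylate 35 (not isolated)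
Conditions: MsCl, Et3N, CH2Cl2, −60 °C; then anhydrous H2O2 in Et2O (large excess), −78 → −20 °C
Reagents that add atoms: hydrogen peroxide, OO
Why: In this perhydrolysis of an allylic mesylate, backside displacement by neutral hydrogen peroxide in a poorly ionising solvent should invert C1 to the (R)-hydroperoxide, and the absence of base spares the α-methylene lactone and both esters.

Compound list

1 | but-2-yn-1-ol | CC#CCO | starting material
2 | cyclic alkenylalanate, sodium salt (five-membered O–Al–C3=C2–C1 ring, two 2-methoxyethoxy groups on aluminium; not isolated) | CC1=CCO[Al-]1(OCCOC)OCCOC.[Na+] | intermediate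
3 | (2Z)-3-iodobut-2-en-1-ol | C/C(I)=C/CO | intermediate
4 | (2Z)-3-iodobut-2-enal | C/C(I)=C/C=O | intermediate
5 | (4S)-4-benzyl-1,3-oxazolidin-2-one | O=C1N[C@@H](Cc2ccccc2)CO1 | starting material
6 | methyl 4-chloro-4-oxobutanoate | COC(=O)CCC(Cl)=O | starting material
7 | N-lithio derivative of 5 (not isolated) | [Li]N1[C@@H](Cc2ccccc2)COC1=O | intermediate
8 | methyl 4-[(4S)-4-benzyl-2-oxo-1,3-oxazolidin-3-yl]-4-oxobutanoate | COC(=O)CCC(=O)N1[C@@H](Cc2ccccc2)COC1=O | intermediate
9 | (Z)-di-n-butylboron enolate of 8 (not isolated) | COC(=O)C/C=C(\OB(CCCC)CCCC)N1[C@@H](Cc2ccccc2)COC1=O | intermediate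
10 | methyl (3S,4S,5Z)-3-{[(4S)-4-benzyl-2-oxo-1,3-oxazolidin-3-yl]carbonyl}-4-hydroxy-6-iodohept-5-enoate (not isolated) | COC(=O)C[C@H](C(=O)N1[C@@H](Cc2ccccc2)COC1=O)[C@H](O)/C=C(/C)I | intermediate
11 | (4S)-4-benzyl-3-{[(2S,3S)-2-[(1Z)-2-iodoprop-1-en-1-yl]-5-oxooxolan-3-yl]carbonyl}-1,3-oxazolidin-2-one | O=C1C[C@H](C(=O)N2[C@@H](Cc3ccccc3)COC2=O)[C@@H](/C=C(/C)I)O1 | intermediate
12 | lithium (2S,3S)-2-[(1Z)-2-iodoprop-1-en-1-yl]-5-oxooxolane-3-carboperoxoate (not isolated) | O=C1C[C@H](C(=O)O[O-])[C@@H](/C=C(/C)I)O1.[Li+] | intermediate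
13 | (2S,3S)-2-[(1Z)-2-iodoprop-1-en-1-yl]-5-oxooxolane-3-carboxylic acid | O=C1C[C@H](C(=O)O)[C@@H](/C=C(/C)I)O1 | intermediate
14 | (4R,5S)-4-(hydroxymethyl)-5-[(1Z)-2-iodoprop-1-en-1-yl]oxolan-2-one | O=C1C[C@H](CO)[C@@H](/C=C(/C)I)O1 | intermediate
15 | (2S,3S)-2-[(1Z)-2-iodoprop-1-en-1-yl]-5-oxooxolane-3-carbaldehyde | O=C1C[C@H](C=O)[C@@H](/C=C(/C)I)O1 | intermediate
16 | (2-bromoprop-2-en-1-yl)trimethylsilane | C=C(Br)C[Si](C)(C)C | starting material
17 | acrolein | C=CC=O | starting material
18 | {3-(trimethylsilyl)prop-1-en-2-yl}magnesium bromide (not isolated) | C=C([Mg]Br)C[Si](C)(C)C | intermediate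
19 | rac-4-[(trimethylsilyl)methyl]penta-1,4-dien-3-ol | C=CC(O)C(=C)C[Si](C)(C)C | intermediate
20 | (3S)-4-[(trimethylsilyl)methyl]penta-1,4-dien-3-ol | C[Si](C)(C)CC(=C)[C@@H](O)C=C | intermediate
21 | tert-butyldimethyl{[(3S)-4-[(trimethylsilyl)methyl]penta-1,4-dien-3-yl]oxy}silane | C[Si](C)(C)CC(=C)[C@@H](O[Si](C)(C)C(C)(C)C)C=C | intermediate
22 | (4R,5S)-4-[(1S,4S)-4-[(tert-butyldimethylsilyl)oxy]-1-hydroxy-3-methylidenehex-5-en-1-yl]-5-[(1Z)-2-iodoprop-1-en-1-yl]oxolan-2-one | O=C1C[C@H]([C@@H](O)CC(=C)[C@@H](O[Si](C)(C)C(C)(C)C)C=C)[C@@H](/C=C(/C)I)O1 | intermediate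
23 | (4S,5S)-4-[(1S,4S)-4-[(tert-butyldimethylsilyl)oxy]-3-methylidene-1-[(triethylsilyl)oxy]hex-5-en-1-yl]-5-[(1Z)-2-iodoprop-1-en-1-yl]oxolan-2-one (cyclisation substrate) | O=C1C[C@H]([C@@H](O[Si](CC)(CC)CC)CC(=C)[C@@H](O[Si](C)(C)C(C)(C)C)C=C)[C@@H](/C=C(/C)I)O1 | intermediate
24 | C3 bis(3-methylbutan-2-yl)borane formed from 23 (boron on the terminal carbon of the former vinyl group; not isolated) | O=C1C[C@H]([C@@H](O[Si](CC)(CC)CC)CC(=C)[C@@H](O[Si](C)(C)C(C)(C)C)CCB(C(C)C(C)C)C(C)C(C)C)[C@@H](/C=C(/C)I)O1 | intermediate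
25 | (3aS,4S,7S,10Z,11aR)-7-[(tert-butyldimethylsilyl)oxy]-10-methyl-6-methylidene-4-[(triethylsilyl)oxy]-3a,4,5,6,7,8,9,11a-octahydrocyclodeca[b]furan-2(3H)-one (cyclisation product) | O=C1C[C@@H]2[C@@H](O[Si](CC)(CC)CC)CC(=C)[C@@H](O[Si](C)(C)C(C)(C)C)CC/C(C)=C\[C@H]2O1 | intermediate
26 | lithium enolate of 25 (not isolated) | [Li]OC1=C[C@@H]2[C@@H](O[Si](CC)(CC)CC)CC(=C)[C@@H](O[Si](C)(C)C(C)(C)C)CC/C(C)=C\[C@H]2O1 | intermediate
27 | 3-[(dimethylamino)methyl] derivative of 25 (C11 epimers) | O=C1C(CN(C)C)[C@@H]2[C@@H](O[Si](CC)(CC)CC)CC(=C)[C@@H](O[Si](C)(C)C(C)(C)C)CC/C(C)=C\[C@H]2O1 | intermediate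
28 | trimethylammonium iodide formed from 27 (not isolated) | O=C1C(C[N+](C)(C)C)[C@@H]2[C@@H](O[Si](CC)(CC)CC)CC(=C)[C@@H](O[Si](C)(C)C(C)(C)C)CC/C(C)=C\[C@H]2O1.[I-] | intermediate
29 | (3aS,4S,7S,10Z,11aR)-7-[(tert-butyldimethylsilyl)oxy]-10-methyl-3,6-dimethylidene-4-[(triethylsilyl)oxy]-3a,4,5,6,7,8,9,11a-octahydrocyclodeca[b]furan-2(3H)-one | O=C1C(=C)[C@@H]2[C@@H](O[Si](CC)(CC)CC)CC(=C)[C@@H](O[Si](C)(C)C(C)(C)C)CC/C(C)=C\[C@H]2O1 | intermediate
30 | (3aR,4S,7S,10Z,11aR)-7-[(tert-butyldimethylsilyl)oxy]-4-hydroxy-10-methyl-3,6-dimethylidene-3a,4,5,6,7,8,9,11a-octahydrocyclodeca[b]furan-2(3H)-one | O=C1C(=C)[C@@H]2[C@@H](O)CC(=C)[C@@H](O[Si](C)(C)C(C)(C)C)CC/C(C)=C\[C@H]2O1 | intermediate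
31 | angelic acid, (2Z)-2-methylbut-2-enoic acid | C/C=C(/C)C(=O)O | starting material
32 | (2Z)-2-methylbut-2-enoic 2,4,6-trichlorobenzoic anhydride (not isolated) | C/C=C(/C)C(=O)OC(=O)c1c(Cl)cc(Cl)cc1Cl | intermediate
33 | (3aR,4S,7S,10Z,11aR)-7-[(tert-butyldimethylsilyl)oxy]-10-methyl-3,6-dimethylidene-2-oxo-2,3,3a,4,5,6,7,8,9,11a-decahydrocyclodeca[b]furan-4-yl (2Z)-2-methylbut-2-enoate | O=C1C(=C)[C@@H]2[C@@H](OC(=O)/C(C)=C\C)CC(=C)[C@@H](O[Si](C)(C)C(C)(C)C)CC/C(C)=C\[C@H]2O1 | intermediate
34 | (3aR,4S,7S,10Z,11aR)-7-hydroxy-10-methyl-3,6-dimethylidene-2-oxo-2,3,3a,4,5,6,7,8,9,11a-decahydrocyclodeca[b]furan-4-yl (2Z)-2-methylbut-2-enoate | O=C1C(=C)[C@@H]2[C@@H](OC(=O)/C(C)=C\C)CC(=C)[C@@H](O)CC/C(C)=C\[C@H]2O1 | intermediate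
35 | C1 methanesulfonate of 34 (7S; not isolated) | O=C1C(=C)[C@@H]2[C@@H](OC(=O)/C(C)=C\C)CC(=C)[C@@H](OS(C)(=O)=O)CC/C(C)=C\[C@H]2O1 | intermediate
36 | (3aR,4S,7R,10Z,11aR)-7-hydroperoxy-10-methyl-3,6-dimethylidene-2-oxo-2,3,3a,4,5,6,7,8,9,11a-decahydrocyclodeca[b]furan-4-yl (2Z)-2-methylbut-2-enoate | C=C1C(=O)O[C@@H]2/C=C(/C)CC[C@@H](OO)C(=C)C[C@H](OC(=O)/C(C)=C\C)[C@@H]12 | target

Total step count: 19
Longest linear sequence: 15 steps (1, 2, 4, 5, 6, 7, 11, 12, 13, 14, 15, 16, 17, 18, 19)

The three steps most likely to fail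

Step 13. Closure of the strained ten-membered ring may lose to oligomerisation, and the alkylboron or alkylpalladium intermediate may be consumed by protodeboronation or β-hydride loss before transmetalation and reductive elimination. The fallback keeps the same C3–C4 coupling but makes it between two fragments and closes the ring at C8–C9 instead. It sets out from 21 and 14 and returns at 25. Allylsilane 21 is hydroborated at its vinyl group with Sia2BH to give the alkylborane F1, which is coupled directly with vinyl iodide 14 (PdCl2(dppf), AsPh3, Cs2CO3, DMF/H2O) to give the open-chain Z-olefin alcohol F2. Dess–Martin oxidation gives the aldehyde F3. BF3·OEt2 at high dilution and −78 °C then closes the ring by intramolecular Hosomi–Sakurai addition of the allylsilane to the C8 aldehyde and gives the ten-membered C8 alcohol F4, whose C8 configuration would have to be secured at this point. TESOTf and 2,6-lutidine convert F4 into 25.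

Step 19. The allylic mesylate may ionise and not undergo direct displacement. That would erode the C1 configuration, shift the oxygen to C14, or let the C4=C5 olefin capture the cation across the ring. The fallback gives up the displacement and introduces the hydroperoxide by an ene reaction. It sets out from 34 and returns at 36. Alcohol 34 is treated with 2-nitrobenzenesulfonylhydrazide, PPh3 and diethyl azodicarboxylate (THF, −30 °C → rt). Mitsunobu displacement gives the allylic sulfonylhydrazine F5, which loses the sulfinic acid to give the allylic diazene F6. Sigmatropic loss of N2 from F6 moves the double bond to C1=C10 and leaves C14 as a methyl group, giving the 1(10),4-diene lactone F7. Dye-sensitised photooxygenation (O2, tetraphenylporphyrin, visible light, CH2Cl2, −20 °C) then carries out a Schenck ene reaction at the electron-rich C1=C10 olefin: a C14 hydrogen is abstracted, oxygen is delivered to C1 and the C10=C14 methylene is restored, which returns to 36. In this variant the C1 configuration would depend on the face of the ring that singlet oxygen approaches.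

Step 11. The open transition state may show poor facial selectivity at C8, and the Lewis acid may ionise the bis-allylic silyl ether of 21. The fallback replaces substrate control by ligand control. It sets out from 21 and returns at 22. N-Bromosuccinimide (CH2Cl2, propylene oxide, −78 °C) converts 21 by bromodesilylation with allyl shift into the allylic bromide F8. F8 and aldehyde 15 are then joined in a Nozaki–Hiyama allylation with CrCl2 and a chiral sulfonamide ligand (THF, rt), in which the ligand on the allylchromium species fixes the C8 configuration, the ligand antipode being chosen to match the Felkin preference of 15. Without a nickel co-catalyst, divalent chromium should leave the vinyl iodide untouched.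

Further compounds

F1 | step 13 | bis(3-methylbutan-2-yl)borane adduct of 21 (boron on the terminal carbon of the former vinyl group) | C[Si](C)(C)CC(=C)[C@@H](O[Si](C)(C)C(C)(C)C)CCB(C(C)C(C)C)C(C)C(C)C
F2 | step 13 | (4R,5R)-5-[(1Z,5S)-5-[(tert-butyldimethylsilyl)oxy]-2-methyl-6-[(trimethylsilyl)methyl]hepta-1,6-dien-1-yl]-4-(hydroxymethyl)oxolan-2-one | O=C1C[C@H](CO)[C@@H](/C=C(/C)CC[C@H](O[Si](C)(C)C(C)(C)C)C(=C)C[Si](C)(C)C)O1
F3 | step 13 | (2R,3S)-2-[(1Z,5S)-5-[(tert-butyldimethylsilyl)oxy]-2-methyl-6-[(trimethylsilyl)methyl]hepta-1,6-dien-1-yl]-5-oxooxolane-3-carbaldehyde | O=C1C[C@H](C=O)[C@@H](/C=C(/C)CC[C@H](O[Si](C)(C)C(C)(C)C)C(=C)C[Si](C)(C)C)O1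
F4 | step 13 | (3aR,4S,7S,10Z,11aR)-7-[(tert-butyldimethylsilyl)oxy]-4-hydroxy-10-methyl-6-methylidene-3a,4,5,6,7,8,9,11a-octahydrocyclodeca[b]furan-2(3H)-one | O=C1C[C@@H]2[C@@H](O)CC(=C)[C@@H](O[Si](C)(C)C(C)(C)C)CC/C(C)=C\[C@H]2O1
F5 | step 19 | C1 N-(2-nitrobenzenesulfonyl)hydrazine formed from 34 with inversion at C1 | O=C1C(=C)[C@@H]2[C@@H](OC(=O)/C(C)=C\C)CC(=C)[C@H](N(N)S(=O)(=O)c3ccccc3[N+](=O)[O-])CC/C(C)=C\[C@H]2O1
F6 | step 19 | C1 monoalkyl diazene formed from F5 | O=C1C(=C)[C@@H]2[C@@H](OC(=O)/C(C)=C\C)CC(=C)[C@H](N=N)CC/C(C)=C\[C@H]2O1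
F7 | step 19 | (3aR,4S,6E,10Z,11aR)-6,10-dimethyl-3-methylidene-2-oxo-2,3,3a,4,5,8,9,11a-octahydrocyclodeca[b]furan-4-yl (2Z)-2-methylbut-2-enoate | O=C1C(=C)[C@@H]2[C@@H](OC(=O)/C(C)=C\C)C/C(C)=C/CC/C(C)=C\[C@H]2O1
F8 | step 11 | {[(3S)-4-(bromomethyl)penta-1,4-dien-3-yl]oxy}(tert-butyl)dimethylsilane | BrCC(=C)[C@@H](O[Si](C)(C)C(C)(C)C)C=C
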